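In a one-step world a dose decays with a single time constant and comes out whole as product. The steps thought possible here can split a dose: partner can react through catalyst intermediate A to left-handed product, through catalyst intermediate B to right-handed product, and can also turn into decomposed reagent by itself.

| flask | left-handed substrate | right-handed substrate | partner | free catalyst | added ligand | remark | time |
|---|---|---|---|---|---|---|---|
| gamma | 1.5 M | 1.5 M | 0.90 M (in portions, 3) | 3 mM | 1.1 mM | run made earlier; portions every 1.2 d |  |
| theta | 1.5 M | 1.5 M | 0.90 M (in portions, 3) | 3 mM | 1.7 mM | run made earlier; portions every 1.2 d |  |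
| eta | 0.75 M | 0.75 M | 0.90 M (in portions, 3) | 3 mM | 2.2 mM | run made earlier; portions every 1.2 d |  |
| red | 1.5 M | 1.5 M | 0.900 M (in portions, 3) | 3.0 mM | 2.2 mM | the portions of partner follow each other after 1.2 d, the first at the start | 25 d |
| violet | 1.5 M | 1.5 M | 0.900 M (in portions, 3) | 3.0 mM | 2.2 mM | the portions of partner follow each other after 2.0 d, the first at the start | 25 d |
| green | 1.5 M | 1.5 M | 0.900 M (in portions, 3) | 3.0 mM | 2.2 mM | the portions of partner follow each other after 3.0 d, the first at the start | 25 d |
| amber | 1.5 M | 1.5 M | 0.900 M (in portions, 3) | 3.0 mM | 2.2 mM | the portions of partner follow each other after 5.0 d, the first at the start | 25 d |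
| teal | 1.5 M | 1.5 M | 0.900 M (in portions, 3) | 3.0 mM | 2.2 mM | the portions of partner follow each other after 6.0 d, the first at the start | 25 d |

| run | time / d | left-handed product / % |
|---|---|---|
| gamma | 1.25 | 2.6 |
| gamma | 4.00 | 7.5 |
| gamma | 8.00 | 8.2 |
| gamma | 10.0 | 7.6 |
| gamma | 15.0 | 7.7 |
| gamma | 20.0 | 7.8 |
| theta | 1.25 | 2.2 |
| theta | 4.00 | 8.3 |
| theta | 8.00 | 8.0 |
| theta | 10.0 | 7.5 |
| theta | 15.0 | 7.6 |
| theta | 20.0 | 7.6 |
| eta | 1.67 | 7.7 |
| eta | 5.00 | 16.0 |
| eta | 10.0 | 15.9 |
| eta | 15.0 | 15.5 |
| eta | 20.0 | 15.6 |

(readings scatter by 0.3 percentage points)

- free catalyst is single-handed; left-handed substrate and right-handed substrate are mirror images of each other, charged as a racemate, each of them at the stated concentration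
- steps thought possible: free catalyst + left-handed substrate <-> catalyst intermediate A; free catalyst + right-handed substrate <-> catalyst intermediate B; partner + catalyst intermediate A -> free catalyst + left-handed product; partner + catalyst intermediate B -> free catalyst + right-handed product; partner -> decomposed reagent; free catalyst + added ligand <-> idle complex
- "hardly changes" means that all values lie within two and a half points (for a concentration: within two and a half percent of the largest)

* [left-handed product] at the end for red, violet, green, amber, teal, in this order
* the shape of the row from first to last (rises, then falls / falls all the way / falls, then rises / hardly changes / rises all the way)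

I treated red through teal as a linear splitter with two times in it: τ, the lifetime of a portion of partner, and T, the time left after the last portion. Each listed step that consumes partner is first order in partner, so at fixed catalyst forms the split contains no partner concentration, and I took spacing to act through those forms. I took those forms to follow the substrates, which drift with the amount reacted rather than with the clock, and the 0.900 M of partner is less than the 3.00 M of substrate.

I read the gain from gamma: its last reading of 7.8% of the substrate charged, against 0.90 M of partner, reads s = 26.0%, the share of charged partner that ends as left-handed product. Theta, with 1.7 mM of added ligand against 1.1 mM, read 7.6% against 7.8%, with a scatter of 0.3 percentage points.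

For τ I used eta. Counting its first portion as finished, the second had given 48.1% of its share after 0.470 d, so τ reads about 0.717 d in eta, a rough figure from one early reading. Teal has the widest spacing, 6.0 d, which still leaves T = 13.0 d, and with eta's τ, T/τ = 18.1. So I expected red through teal to finish their partner and hold s times the charge, 0.234 M.

The forecast put red at 0.23 M and teal at 0.23 M, with the row's shape "hardly changes", holding that the “split therefore doesn't depend on partner concentration”.

The flasks gave 0.231 M in red and 0.231 M in teal, and the row's shape was "hardly changes"; teal held 0% of its partner at 25.0 d, the limiting reagent, and the gradual adding made no visible difference to its left-handed product.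

    free catalyst + left-handed substrate ⇌ catalyst intermediate A (K = 1.00 /M, k = 20.0 /M/min)
    free catalyst + right-handed substrate ⇌ catalyst intermediate B (K = 5.80 /M, k = 20.0 /M/min)
    partner + catalyst intermediate A → free catalyst + left-handed product (k = 1.10 /M/min)
    partner + catalyst intermediate B → free catalyst + right-handed product (k = 0.400 /M/min)
    partner → decomposed reagent (k = 4.20 × 10⁻⁴ /min)
    free catalyst + added ligand ⇌ idle complex (K = 530 /M, k = 5.70 /M/min)

Carried to eta, s gives 15.6% of the substrate charged there, and eta read 15.6% at 20.0 d.

(The runs are simulated for an exercise; scatter was added.)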